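## The problem

Target 22 is a (2S)-flavanone of the naringenin type carrying a (2S)-1-methylpiperidin-2-yl group on C6. Ring A is a phloroglucinol nucleus with one free position (C8), ring C is the dihydropyranone, and ring B is a 4-hydroxyphenyl group on C2. The piperidine is bonded through its C2 to C6, between the C5 and C7 hydroxyls. The C8 isomer differs only in which ortho position carries the C4 carbonyl, so the aryl–piperidine bond and the distinction of O1 from O5 and O7 must be settled before ring C exists. The two stereocentres, C2 of ring C and C2 of the piperidine, are separated by ring A and cannot control each other; each needs its own source of chirality. C2 is the fragile one: the β-aryloxy ketone opens by retro-oxa-Michael reaction to the 2'-hydroxychalcone under base, more readily once the phenols and the basic nitrogen are free. It should therefore be set late and followed only by neutral or acidic operations. Ring A is open to oxidation and to electrophiles such as formaldehyde, and a free tertiary amine would bind an electrophilic metal catalyst, so nitrogen travels as a carbamate and the phenols as ethers. The enabling feature is that C2 is a benzylic carbon bonded to O1 and lies six atoms from C3 along C4, C4a, C8a and O1. A carbene at C3 can therefore insert into a C–H bond of a ring B benzyl ether on O1, and because the fifth atom is an oxygen without hydrogen, the only ring that can form is ring C.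

## Retrosynthesis

**End game, 22 ⇒ 21 ⇒ 20 ⇒ 18.** The first cuts are to protecting groups: the ring B O–benzyl bond (22 ⇒ 21), the O–Si bonds at O5 and O7 (21 ⇒ 20), and the N–methyl bond, traded for the carbamate (20 ⇒ 18). This order is preferred because methylation with formaldehyde must precede release of the ring A phenols, and because a final hydrogenolysis leaves only a volatile by-product beside a polar aminophenol. Compound 18 has the same skeleton, but every heteroatom is masked, which the carbene chemistry before it requires. All forward steps must be neutral or acidic so that C2 is not lost by ring opening.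

**Ring C, 18 ⇒ 17.** The C2–C3 bond is cut, which opens ring C and removes the C2 stereocentre; the precursor is diazomethyl ketone 17, in which ring B is attached only as an ether on O1. Cutting O1–C2 instead leads back to a chalcone whose closure is reversible and gives no absolute control at C2. Cutting C4–C4a requires a strongly acidic acylation next to an ionisable benzylic ether. Cutting C2–aryl (aryl addition to a chromone) is viable but wastes the O1 substituent and is held in reserve. Compound 17 has one stereocentre and no ring C. The forward step asks a chiral dirhodium tetracarboxylate to choose C–H insertion over attack on the ether oxygen and to tell the two benzylic hydrogens apart.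

**Diazoacetyl group, 17 ⇒ 15 ⇒ 13 ⇒ 12.** The C3=N2 unit is removed to give methyl ketone 15, the C4–C4a bond is cut to give aryl bromide 13, and the C–Br bond is cut to give arene 12. The attraction of 12 is its local twofold symmetry about the aryl–piperidine axis: its two free ring positions are equivalent, so bromination has no regiochemical question. This is preferred over an acid chloride with a diazoalkane, which would expose the carbamate and the 4-alkoxybenzyl ether to hydrogen chloride at a hindered acyl centre. The forward steps ask for clean monobromination, a short-lived aryllithium and a diazo transfer that touches only the acetyl methyl group.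

**Ring A, 12 ⇒ 11 ⇒ 5 + 8.** After one O–Si bond is cut (12 ⇒ 11), ring A is disconnected at C5–C6, C7–C8 and C4a–C5 into siloxyalkyne 5 and cyclobutenone 8. A benzannulation is preferred over arylation of a piperidine precursor because it builds the ring on the carbon that already carries the stereocentre. The mechanism puts the piperidine between two oxygens and the third oxygen para to it. Carrying the ring B benzyl ether on 8 means that O1 arrives already bearing the insertion substrate. The precursors are an alkyne with one stereocentre and an achiral four-membered ring. The forward step asks a donor-substituted cyclobutenone to open thermally and be trapped by the ynol ether.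

**Building blocks, 5 ⇒ 2 ⇒ 1 and 8 ⇒ 6 + 7.** The alkyne carbon attached to the piperidine is removed (a one-carbon insertion next to the ester carbonyl of 2), and 2 is the methyl ester of commercial acid 1. Cyclobutenone 8 is cut at its enol ether C–O bond into the commercial pair 6 and 7. The ester route is preferred over building the alkyne from an aldehyde because it reaches 5 from 2 in one operation. The forward reaction must not enolise toward the amino-substituted carbon.

## Roads not taken

**Alternative 1:** The cut runs through the piperidine, at C2''–C3'' and N1''–C6'' (double primes for the piperidine), so ring A arrives as a finished phloroglucinaldehyde ether.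
- **Forward key step:** the (R)-sulfinyl aldimine A1 takes up the Grignard reagent A2 through a magnesium chelate, and base closes the N–C6'' bond in the same flask to give sulfinyl piperidine A3.
- **Merits:** cheap components, a well-understood stereochemical model, access to either enantiomer, and no pericyclic cascade.
- **Weak points:** addition to an aldimine flanked by two ortho substituents; later acid treatment to trade the sulfinyl group for methyl beside an acetal; and A3 says nothing about ring C. C2 still has to be set, and benzyl ethers on O5 and O7 would offer competing C–H bonds to a carbene at C3, so the oxygen pattern would need reworking.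
- **Comparison:** for the piperidine stereocentre alone this road is at least as dependable as step 4, and it is kept as the fallback for that step. The chosen plan sets against it a stereocentre taken from the chiral pool with no auxiliary to attach and remove, and an O1 benzyl ether that arrives in the ring-forming step.

**Alternative 2:** The cut is C4–C4a.
- **Forward key step:** the (S)-configured β-aryloxy acid A4, activated as a mixed anhydride, acylates the ring ortho to the ether oxygen and closes ring C to give flavanone A5. The phenol ether is symmetric about the aryl–piperidine axis, so either ortho position gives the same product.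
- **Merits:** C2 is bought from a separately made enantioenriched 3-aryl-3-hydroxypropanoate; the N-methyl group is already present; all oxygen protecting groups fall in one hydrogenolysis; and every reaction type has precedent, which the chosen key step cannot claim.
- **Weak points:** A4 is a β-aryloxy acyl electrophile with a benzylic C–O bond. Under strongly acidic acylation it can eliminate to the cinnamate or ionise at C2, and either path erases the stereocentre. The etherification with inversion at a benzylic carbinol is itself prone to partial loss of configuration. The amine must be carried as a salt through an electrophilic step.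
- **Comparison:** the shorter end game and firmer precedent are on its side. The chosen plan forms C2 in the ring-closing event under neutral conditions and catalyst control, so the stereocentre never exists in an open-chain, elimination-prone form.

**Alternative 3:** The cut is ring A itself, at C5–C6, C7–C8 and C4a–C5.
- **Forward key step:** heating siloxyalkyne 5 with cyclobutenone A6 gives phenol A7 with three differently substituted oxygens.
- **Merits:** the stereocentre comes from L-pipecolic acid, the regiochemistry is fixed by the mechanism, and O1, O5 and O7 are differentiated.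
- **Relation to the chosen route:** this is the same ring A construction used in step 4; the difference is what follows it.
- **Weak points:** from A7, ring C would be completed by conventional means (ortho-acylation, chalcone, oxa-Michael closure). These are known reactions, a real advantage over the untested step 9, but the reversible closure puts C2 under thermodynamic control with only a remote stereocentre, so a mixture of C2 epimers is to be expected. Steering A7 to the insertion substrate instead would cost removal and replacement of the 4-methoxybenzyl group.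
- **Comparison:** the chosen plan sets catalyst-controlled formation of C2, and a sequence two steps shorter (the ring B benzyl ether rides in on 8), against the firmer precedent of this road.

Key step: step 9

Assumption: Rh2(PTTL)4, dirhodium tetrakis[N-phthaloyl-tert-leucinate], is taken in step 9 as whichever enantiomer delivers the 2S flavanone.

## Route

Step 1
Reactants: 1 (2S)-1-(tert-butoxycarbonyl)piperidine-2-carboxylic acid
Product: 2 1-tert-butyl 2-methyl (2S)-piperidine-1,2-dicarboxylate
Conditions: MeI, K2CO3, DMF, 23 °C
Reagents that add atoms: iodomethane, CI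
Why: Carboxylate O-alkylation (SN2 on iodomethane); carbonate does not deprotonate the carbamate-protected α-carbon, so the stereocentre is carried over unchanged.

Step 2
Reactants: 2 1-tert-butyl 2-methyl (2S)-piperidine-1,2-dicarboxylate
Product: 5 tert-butyl (2S)-2-[(triisopropylsilyloxy)ethynyl]piperidine-1-carboxylate, via lithium dibromoenolate 3 (not isolated), via lithium ynolate 4 (not isolated)
Conditions: CH2Br2, lithium 2,2,6,6-tetramethylpiperidide, THF, −78 °C; add 2; LiN(SiMe3)2, then n-BuLi, −78 → 20 °C; i-Pr3SiCl, 0 °C
Reagents that add atoms: dibromomethane, BrCBr; chlorotriisopropylsilane, CC(C)[Si](Cl)(C(C)C)C(C)C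
Why: Kowalski ester homologation stopped at the ynolate: acylation of LiCHBr2, enolisation at the far more acidic dibromomethyl hydrogen to 3, bromine–lithium exchange and 1,2-shift of the piperidinyl carbon with retention give 4, which the bulky silyl chloride traps on oxygen. The carbonyl is masked as a tetrahedral adduct and then as enolate 3, so the amino-substituted carbon should not be enolised.

Step 3
Reactants: 6 3-ethoxycyclobut-2-en-1-one; 7 [4-(benzyloxy)phenyl]methanol
Product: 8 3-[4-(benzyloxy)benzyloxy]cyclobut-2-en-1-one
Conditions: pyridinium p-toluenesulfonate (cat.), toluene, 45 °C, reduced pressure (−EtOH)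
Reagents that add atoms: none
Why: Acid-catalysed transetherification of a vinylogous ester (addition of the alcohol at C3 of the O-protonated enone, loss of ethanol), driven by removal of ethanol; the weak pyridinium acid is chosen so that the 4-alkoxybenzyl alcohol is not ionised.

Step 4
Reactants: 5 tert-butyl (2S)-2-[(triisopropylsilyloxy)ethynyl]piperidine-1-carboxylate; 8 3-[4-(benzyloxy)benzyloxy]cyclobut-2-en-1-one
Product: 11 tert-butyl (2S)-2-{4-[4-(benzyloxy)benzyloxy]-2-hydroxy-6-(triisopropylsilyloxy)phenyl}piperidine-1-carboxylate, via vinylketene 9 (not isolated), via vinylcyclobutenone 10 (not isolated)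
Conditions: toluene, 80 → 110 °C
Reagents that add atoms: none
Why: Danheiser benzannulation with a siloxyalkyne as ketenophile: 4π electrocyclic opening of 8 gives 9, regioselective [2+2] cycloaddition (nucleophilic alkyne carbon to the ketene carbon) gives 10, and a second 4π opening, 6π electrocyclisation and tautomerisation deliver the phenol. The mechanism places the piperidine between the hydroxyl and the silyl ether and the ring B benzyl ether para to it; the piperidine stereocentre is a spectator.

Step 5
Reactants: 11 tert-butyl (2S)-2-{4-[4-(benzyloxy)benzyloxy]-2-hydroxy-6-(triisopropylsilyloxy)phenyl}piperidine-1-carboxylate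
Product: 12 tert-butyl (2S)-2-{4-[4-(benzyloxy)benzyloxy]-2,6-bis(triisopropylsilyloxy)phenyl}piperidine-1-carboxylate
Conditions: i-Pr3SiCl, imidazole, DMAP (cat.), DMF, 50 °C
Reagents that add atoms: chlorotriisopropylsilane, CC(C)[Si](Cl)(C(C)C)C(C)C
Why: Phenol silylation; the chloride–imidazole system leaves the carbamate untouched, which a silyl triflate would not. The second silyl ether makes ring A locally twofold-symmetric, so its two free positions become equivalent.

Step 6
Reactants: 12 tert-butyl (2S)-2-{4-[4-(benzyloxy)benzyloxy]-2,6-bis(triisopropylsilyloxy)phenyl}piperidine-1-carboxylate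
Product: 13 tert-butyl (2S)-2-{4-[4-(benzyloxy)benzyloxy]-3-bromo-2,6-bis(triisopropylsilyloxy)phenyl}piperidine-1-carboxylate
Conditions: N-bromosuccinimide (1.0 equiv), CH2Cl2, −20 °C, dark
Reagents that add atoms: N-bromosuccinimide, O=C1CCC(=O)N1Br
Why: Electrophilic aromatic bromination of the ring with three oxygen donors, which is far more reactive than the two monoalkoxy rings; both free positions are equivalent, and one equivalent at low temperature should stop at the monobromide.

Step 7
Reactants: 13 tert-butyl (2S)-2-{4-[4-(benzyloxy)benzyloxy]-3-bromo-2,6-bis(triisopropylsilyloxy)phenyl}piperidine-1-carboxylate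
Product: 15 tert-butyl (2S)-2-{3-acetyl-4-[4-(benzyloxy)benzyloxy]-2,6-bis(triisopropylsilyloxy)phenyl}piperidine-1-carboxylate, via aryllithium 14 (not isolated)
Conditions: n-BuLi, THF, −78 °C; MeC(O)N(OMe)Me, −78 → 0 °C; aq. NH4Cl
Reagents that add atoms: N-methoxy-N-methylacetamide, CON(C)C(C)=O
Why: Bromine–lithium exchange followed by Weinreb ketone synthesis; the chelated tetrahedral adduct prevents over-addition, and at −78 °C the exchange is faster than attack on the carbamate or deprotonation of the benzylic ether.

Step 8
Reactants: 15 tert-butyl (2S)-2-{3-acetyl-4-[4-(benzyloxy)benzyloxy]-2,6-bis(triisopropylsilyloxy)phenyl}piperidine-1-carboxylate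
Product: 17 tert-butyl (2S)-2-{4-[4-(benzyloxy)benzyloxy]-3-(diazoacetyl)-2,6-bis(triisopropylsilyloxy)phenyl}piperidine-1-carboxylate, via trifluoroacetyl diketone 16 (not isolated)
Conditions: LiN(SiMe3)2, THF, −78 °C; CF3CO2CH2CF3; then MeSO2N3, Et3N, H2O (1 equiv), MeCN, 23 °C
Reagents that add atoms: methanesulfonyl azide, CS(=O)(=O)N=[N+]=[N-]
Why: Detrifluoroacetylative (Regitz-type deacylative) diazo transfer: the methyl ketone enolate is trifluoroacetylated to 16, which is acidic enough to accept the diazo group from the sulfonyl azide and then passes its trifluoroacetyl group to the sulfonamide. Only the acetyl methyl group reacts, and the conditions are mild to silyl ethers, carbamate and benzyl ethers.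

Step 9
Reactants: 17 tert-butyl (2S)-2-{4-[4-(benzyloxy)benzyloxy]-3-(diazoacetyl)-2,6-bis(triisopropylsilyloxy)phenyl}piperidine-1-carboxylate
Product: 18 tert-butyl (2S)-2-{(2S)-2-[4-(benzyloxy)phenyl]-4-oxo-5,7-bis(triisopropylsilyloxy)-3,4-dihydro-2H-chromen-6-yl}piperidine-1-carboxylate
Conditions: Rh2(PTTL)4 (2 mol %, enantiomer chosen for the 2S configuration of ring C), toluene, −40 → 0 °C, slow addition of 17
Reagents that add atoms: none
Why: Proposed new method: loss of N2 from 17 at the dirhodium core gives an electrophilic metal carbene at C3 that inserts, through a three-centre transition state with hydride-shift character, into a C–H bond of the O1 methylene, which is activated by the oxygen lone pair and by the 4-benzyloxyphenyl ring. The closest known reaction type is the dirhodium-carboxylate-catalysed C–H insertion of 2-alkoxyaryl diazoketones to chroman-4-ones; its use on a terminal diazomethyl ketone with a chiral catalyst to give a 2-arylchromanone as one enantiomer is not established. Ring C closes as a six-membered ring by 1,6-insertion, because the 1,5-position is O1 and carries no hydrogen. C2 is set by the catalyst: the phthalimido walls of the tert-leucinate ligands choose between the two diastereotopic benzylic hydrogens and insertion goes with retention, while the piperidine stereocentre across ring A should have little influence. The step needs chemoselectivity for insertion over attack of O1 on the carbene, which would give an oxonium ylide and then a benzofuran-3-one by [1,2]-benzyl shift. In the substrate, the O1 lone pair is delocalised into the acylated ring and so is weakly nucleophilic, and the benzylic C–H bond is electron-rich; the bulky carboxylate ligands, the non-polar solvent and the low temperature work in the same direction. O5 and O7 are silyl ethers with no C–H bond α to oxygen, the carbamate keeps nitrogen from binding rhodium, and slow addition suppresses carbene dimerisation.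

Step 10
Reactants: 18 tert-butyl (2S)-2-{(2S)-2-[4-(benzyloxy)phenyl]-4-oxo-5,7-bis(triisopropylsilyloxy)-3,4-dihydro-2H-chromen-6-yl}piperidine-1-carboxylate
Product: 20 (2S)-2-[4-(benzyloxy)phenyl]-6-[(2S)-1-methylpiperidin-2-yl]-5,7-bis(triisopropylsilyloxy)-2,3-dihydro-4H-chromen-4-one, via piperidinium trifluoroacetate 19 (not isolated)
Conditions: CF3CO2H, CH2Cl2, 0 °C; concentrate; then aq. CH2O, NaBH(OAc)3, Et3N, ClCH2CH2Cl, 0 → 23 °C
Reagents that add atoms: formaldehyde, C=O
Why: Acidolysis of the tert-butyl carbamate, then reductive amination (iminium reduction by NaBH(OAc)3), which should not reduce the hindered aryl ketone. Methylation is done while O5 and O7 are still silylated, so that C8 of ring A cannot enter a Mannich reaction with formaldehyde.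

Step 11
Reactants: 20 (2S)-2-[4-(benzyloxy)phenyl]-6-[(2S)-1-methylpiperidin-2-yl]-5,7-bis(triisopropylsilyloxy)-2,3-dihydro-4H-chromen-4-one
Product: 21 (2S)-2-[4-(benzyloxy)phenyl]-5,7-dihydroxy-6-[(2S)-1-methylpiperidin-2-yl]-2,3-dihydro-4H-chromen-4-one
Conditions: HF·pyridine, THF, 0 → 23 °C
Reagents that add atoms: none
Why: Fluoride cleavage of the two aryl silyl ethers in an acidic medium; the amine stays protonated, so base-induced opening of ring C and loss of the C2 configuration are avoided.

Step 12
Reactants: 21 (2S)-2-[4-(benzyloxy)phenyl]-5,7-dihydroxy-6-[(2S)-1-methylpiperidin-2-yl]-2,3-dihydro-4H-chromen-4-one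
Product: 22 (2S)-5,7-dihydroxy-2-(4-hydroxyphenyl)-6-[(2S)-1-methylpiperidin-2-yl]-2,3-dihydro-4H-chromen-4-one
Conditions: H2 (1 atm), Pd/C, AcOH (1 equiv), EtOAc/MeOH, 23 °C
Reagents that add atoms: none
Why: Hydrogenolysis of the primary aryl benzyl ether, which should be much faster than cleavage of the ring benzylic C2–O1 and piperidine C–N bonds if the reaction is stopped when 21 is consumed. One equivalent of acetic acid keeps the amine from slowing the catalyst and from acting as a base toward ring C.

## Compound list

1 | (2S)-1-(tert-butoxycarbonyl)piperidine-2-carboxylic acid | CC(C)(C)OC(=O)N1CCCC[C@H]1C(=O)O | starting material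
2 | 1-tert-butyl 2-methyl (2S)-piperidine-1,2-dicarboxylate | CC(C)(C)OC(=O)N1CCCC[C@H]1C(=O)OC | intermediate
3 | lithium enolate of tert-butyl (2S)-2-(dibromoacetyl)piperidine-1-carboxylate | CC(C)(C)OC(=O)N1CCCC[C@H]1C(O[Li])=C(Br)Br | intermediate
4 | lithium 2-[(2S)-1-(tert-butoxycarbonyl)piperidin-2-yl]ethynolate | CC(C)(C)OC(=O)N1CCCC[C@H]1C#CO[Li] | intermediate
5 | tert-butyl (2S)-2-[(triisopropylsilyloxy)ethynyl]piperidine-1-carboxylate | CC(C)(C)OC(=O)N1CCCC[C@H]1C#CO[Si](C(C)C)(C(C)C)C(C)C | intermediate
6 | 3-ethoxycyclobut-2-en-1-one | CCOC1=CC(=O)C1 | starting material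
7 | [4-(benzyloxy)phenyl]methanol | OCc1ccc(OCc2ccccc2)cc1 | starting material
8 | 3-[4-(benzyloxy)benzyloxy]cyclobut-2-en-1-one | O=C1C=C(OCc2ccc(OCc3ccccc3)cc2)C1 | intermediate
9 | 3-[4-(benzyloxy)benzyloxy]buta-1,3-dien-1-one | C=C(OCc1ccc(OCc2ccccc2)cc1)C=C=O | intermediate
10 | tert-butyl (2S)-2-[3-{1-[4-(benzyloxy)benzyloxy]ethenyl}-4-oxo-2-(triisopropylsilyloxy)cyclobut-1-en-1-yl]piperidine-1-carboxylate (both configurations at the ring sp3 carbon) | CC(C)(C)OC(=O)N1CCCC[C@H]1C1=C(O[Si](C(C)C)(C(C)C)C(C)C)C(C(=C)OCc2ccc(OCc3ccccc3)cc2)C1=O | intermediate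
11 | tert-butyl (2S)-2-{4-[4-(benzyloxy)benzyloxy]-2-hydroxy-6-(triisopropylsilyloxy)phenyl}piperidine-1-carboxylate | CC(C)(C)OC(=O)N1CCCC[C@H]1c1c(O)cc(OCc2ccc(OCc3ccccc3)cc2)cc1O[Si](C(C)C)(C(C)C)C(C)C | intermediate
12 | tert-butyl (2S)-2-{4-[4-(benzyloxy)benzyloxy]-2,6-bis(triisopropylsilyloxy)phenyl}piperidine-1-carboxylate | CC(C)(C)OC(=O)N1CCCC[C@H]1c1c(O[Si](C(C)C)(C(C)C)C(C)C)cc(OCc2ccc(OCc3ccccc3)cc2)cc1O[Si](C(C)C)(C(C)C)C(C)C | intermediate
13 | tert-butyl (2S)-2-{4-[4-(benzyloxy)benzyloxy]-3-bromo-2,6-bis(triisopropylsilyloxy)phenyl}piperidine-1-carboxylate | CC(C)(C)OC(=O)N1CCCC[C@H]1c1c(O[Si](C(C)C)(C(C)C)C(C)C)cc(OCc2ccc(OCc3ccccc3)cc2)c(Br)c1O[Si](C(C)C)(C(C)C)C(C)C | intermediate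
14 | tert-butyl (2S)-2-{4-[4-(benzyloxy)benzyloxy]-3-lithio-2,6-bis(triisopropylsilyloxy)phenyl}piperidine-1-carboxylate | CC(C)(C)OC(=O)N1CCCC[C@H]1c1c(O[Si](C(C)C)(C(C)C)C(C)C)cc(OCc2ccc(OCc3ccccc3)cc2)c([Li])c1O[Si](C(C)C)(C(C)C)C(C)C | intermediate
15 | tert-butyl (2S)-2-{3-acetyl-4-[4-(benzyloxy)benzyloxy]-2,6-bis(triisopropylsilyloxy)phenyl}piperidine-1-carboxylate | CC(C)(C)OC(=O)N1CCCC[C@H]1c1c(O[Si](C(C)C)(C(C)C)C(C)C)cc(OCc2ccc(OCc3ccccc3)cc2)c(C(C)=O)c1O[Si](C(C)C)(C(C)C)C(C)C | intermediate
16 | tert-butyl (2S)-2-{4-[4-(benzyloxy)benzyloxy]-3-(4,4,4-trifluoro-3-oxobutanoyl)-2,6-bis(triisopropylsilyloxy)phenyl}piperidine-1-carboxylate | CC(C)(C)OC(=O)N1CCCC[C@H]1c1c(O[Si](C(C)C)(C(C)C)C(C)C)cc(OCc2ccc(OCc3ccccc3)cc2)c(C(=O)CC(=O)C(F)(F)F)c1O[Si](C(C)C)(C(C)C)C(C)C | intermediate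
17 | tert-butyl (2S)-2-{4-[4-(benzyloxy)benzyloxy]-3-(diazoacetyl)-2,6-bis(triisopropylsilyloxy)phenyl}piperidine-1-carboxylate | CC(C)(C)OC(=O)N1CCCC[C@H]1c1c(O[Si](C(C)C)(C(C)C)C(C)C)cc(OCc2ccc(OCc3ccccc3)cc2)c(C(=O)C=[N+]=[N-])c1O[Si](C(C)C)(C(C)C)C(C)C | intermediate
18 | tert-butyl (2S)-2-{(2S)-2-[4-(benzyloxy)phenyl]-4-oxo-5,7-bis(triisopropylsilyloxy)-3,4-dihydro-2H-chromen-6-yl}piperidine-1-carboxylate | CC(C)(C)OC(=O)N1CCCC[C@H]1c1c(O[Si](C(C)C)(C(C)C)C(C)C)cc2c(c1O[Si](C(C)C)(C(C)C)C(C)C)C(=O)C[C@@H](c1ccc(OCc3ccccc3)cc1)O2 | intermediate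
19 | (2S)-2-[4-(benzyloxy)phenyl]-6-[(2S)-piperidin-2-yl]-5,7-bis(triisopropylsilyloxy)-2,3-dihydro-4H-chromen-4-one trifluoroacetate | N1CCCC[C@H]1c1c(O[Si](C(C)C)(C(C)C)C(C)C)cc2c(c1O[Si](C(C)C)(C(C)C)C(C)C)C(=O)C[C@@H](c1ccc(OCc3ccccc3)cc1)O2.OC(=O)C(F)(F)F | intermediate
20 | (2S)-2-[4-(benzyloxy)phenyl]-6-[(2S)-1-methylpiperidin-2-yl]-5,7-bis(triisopropylsilyloxy)-2,3-dihydro-4H-chromen-4-one | CN1CCCC[C@H]1c1c(O[Si](C(C)C)(C(C)C)C(C)C)cc2c(c1O[Si](C(C)C)(C(C)C)C(C)C)C(=O)C[C@@H](c1ccc(OCc3ccccc3)cc1)O2 | intermediate
21 | (2S)-2-[4-(benzyloxy)phenyl]-5,7-dihydroxy-6-[(2S)-1-methylpiperidin-2-yl]-2,3-dihydro-4H-chromen-4-one | CN1CCCC[C@H]1c1c(O)cc2c(c1O)C(=O)C[C@@H](c1ccc(OCc3ccccc3)cc1)O2 | intermediate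
22 | (2S)-5,7-dihydroxy-2-(4-hydroxyphenyl)-6-[(2S)-1-methylpiperidin-2-yl]-2,3-dihydro-4H-chromen-4-one | CN1CCCC[C@H]1c1c(O)cc2c(c1O)C(=O)C[C@@H](c1ccc(O)cc1)O2 | target

## Step count and least certain steps

Total: 12 steps. Longest linear sequence: 11 steps (1 → 2 → 5 → 11 → 12 → 13 → 15 → 17 → 18 → 20 → 21 → 22); step 3 is a one-step side branch.

**Step 9 (key step, proposed new method).** The most likely failure is attack of the O1 lone pair on the carbene, followed by [1,2]-shift of the benzyl group, because a five-membered ylide is geometrically easy and the 4-alkoxybenzyl group migrates well. The second risk is poor discrimination between the two benzylic hydrogens, because an unsubstituted acceptor carbene reacts through an early transition state. Tuning within the catalyst family comes first. The fallback uses known chemistry, sets out from 15 and comes back at 18: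
- Oxidative cleavage of the O1 ether of 15 with 2,3-dichloro-5,6-dicyano-1,4-benzoquinone in wet CH2Cl2 would give tert-butyl (2S)-2-[3-acetyl-4-hydroxy-2,6-bis(triisopropylsilyloxy)phenyl]piperidine-1-carboxylate F1.
- Condensation with N,N-dimethylformamide dimethyl acetal would give the enaminone tert-butyl (2S)-2-{3-[(2E)-3-(dimethylamino)prop-2-enoyl]-4-hydroxy-2,6-bis(triisopropylsilyloxy)phenyl}piperidine-1-carboxylate F2.
- Warm acetic acid would close F2 to the chromone tert-butyl (2S)-2-[4-oxo-5,7-bis(triisopropylsilyloxy)-4H-chromen-6-yl]piperidine-1-carboxylate F3.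
- Asymmetric conjugate addition of 4-(benzyloxy)phenylboronic acid to F3, catalysed by Pd(O2CCF3)2 with the enantiomer of 4-tert-butyl-2-(pyridin-2-yl)-4,5-dihydrooxazole that delivers the 2S product (NH4PF6, H2O, ClCH2CH2Cl, 60 °C), would give 18.

**Step 4.** The most likely failure is slow electrocyclic opening of the donor-substituted cyclobutenone, so that oligomerisation of 8 or thermal decay of 5 outruns the cycloaddition, or arrest at the vinylcyclobutenone stage. The fallback annulates the piperidine onto a finished ring A; it sets out from 7 and comes back at 12: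
- Mitsunobu etherification (PPh3, diisopropyl azodicarboxylate) of the most acidic 4-hydroxyl of commercial 2,4,6-trihydroxybenzaldehyde with 7 would give 4-[4-(benzyloxy)benzyloxy]-2,6-dihydroxybenzaldehyde F4.
- Silylation (i-Pr3SiCl, imidazole) would give 4-[4-(benzyloxy)benzyloxy]-2,6-bis(triisopropylsilyloxy)benzaldehyde F5.
- Condensation with (R)-2-methylpropane-2-sulfinamide and Ti(OEt)4 would give (R)-N-{(E)-[4-[4-(benzyloxy)benzyloxy]-2,6-bis(triisopropylsilyloxy)phenyl]methylidene}-2-methylpropane-2-sulfinamide F6.
- Chelate-controlled addition of 4-chlorobutylmagnesium bromide A2 in CH2Cl2 would give (R)-N-{(1S)-1-[4-[4-(benzyloxy)benzyloxy]-2,6-bis(triisopropylsilyloxy)phenyl]-5-chloropentyl}-2-methylpropane-2-sulfinamide F7.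
- NaH would close F7 to (2S)-2-{4-[4-(benzyloxy)benzyloxy]-2,6-bis(triisopropylsilyloxy)phenyl}-1-[(R)-tert-butylsulfinyl]piperidine F8.
- Brief HCl in methanol at 0 °C would give (2S)-2-{4-[4-(benzyloxy)benzyloxy]-2,6-bis(triisopropylsilyloxy)phenyl}piperidine F9, and di-tert-butyl dicarbonate with Et3N would convert F9 into 12.

**Step 2.** The most likely failure is enolisation toward the amino-substituted carbon at the ketone stage (loss of configuration), or incomplete rearrangement of the carbenoid. The fallback makes the ynolate by oxidation of an acetylide; it sets out from 2 and comes back at 5: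
- Reduction with i-Bu2AlH at −78 °C would give tert-butyl (2S)-2-formylpiperidine-1-carboxylate F10.
- Ohira–Bestmann homologation (dimethyl (1-diazo-2-oxopropyl)phosphonate, K2CO3, MeOH, 0 °C) would give tert-butyl (2S)-2-ethynylpiperidine-1-carboxylate F11.
- Lithiation of F11 with n-BuLi, oxidation of the acetylide with lithium tert-butyl peroxide to ynolate 4, and silylation with i-Pr3SiCl would give 5.

**Step 3.** The most likely failure is acid-induced ionisation of the 4-alkoxybenzyl alcohol (self-etherification), or hydrolytic opening of the strained vinylogous ester before exchange. The fallback replaces exchange by O-alkylation of the vinylogous acid; it sets out from 6 and comes back at 8: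
- Hydrolysis of 6 with dilute aqueous acid would give cyclobutane-1,3-dione F12, which exists largely as its enol.
- Mitsunobu reaction of F12 with 7 (PPh3, diisopropyl azodicarboxylate, THF, 0 °C) would give 8.

**Step 7.** The most likely failure is proton transfer from the enolisable amide to the hindered aryllithium, which would return debrominated arene; migration of silicon from oxygen to the lithiated carbon on warming is a second risk. The fallback uses a small, non-enolisable electrophile and an Arndt–Eistert-type acylation of a diazoalkane, by-passing 15 and step 8; it sets out from 13 and comes back at 17: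
- Exchange as before and quenching of 14 with CO2 would give 6-[4-(benzyloxy)benzyloxy]-3-[(2S)-1-(tert-butoxycarbonyl)piperidin-2-yl]-2,4-bis(triisopropylsilyloxy)benzoic acid F13.
- 1-Chloro-N,N,2-trimethylprop-1-en-1-amine under neutral conditions would give 6-[4-(benzyloxy)benzyloxy]-3-[(2S)-1-(tert-butoxycarbonyl)piperidin-2-yl]-2,4-bis(triisopropylsilyloxy)benzoyl chloride F14.
- (Trimethylsilyl)diazomethane in MeCN/THF at 0 °C would convert F14 into 17.

## Further compounds

F1 | step 9 | tert-butyl (2S)-2-[3-acetyl-4-hydroxy-2,6-bis(triisopropylsilyloxy)phenyl]piperidine-1-carboxylate | CC(C)(C)OC(=O)N1CCCC[C@H]1c1c(O[Si](C(C)C)(C(C)C)C(C)C)cc(O)c(C(C)=O)c1O[Si](C(C)C)(C(C)C)C(C)C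
F2 | step 9 | tert-butyl (2S)-2-{3-[(2E)-3-(dimethylamino)prop-2-enoyl]-4-hydroxy-2,6-bis(triisopropylsilyloxy)phenyl}piperidine-1-carboxylate | CC(C)(C)OC(=O)N1CCCC[C@H]1c1c(O[Si](C(C)C)(C(C)C)C(C)C)cc(O)c(C(=O)/C=C/N(C)C)c1O[Si](C(C)C)(C(C)C)C(C)C
F3 | step 9 | tert-butyl (2S)-2-[4-oxo-5,7-bis(triisopropylsilyloxy)-4H-chromen-6-yl]piperidine-1-carboxylate | CC(C)(C)OC(=O)N1CCCC[C@H]1c1c(O[Si](C(C)C)(C(C)C)C(C)C)cc2occc(=O)c2c1O[Si](C(C)C)(C(C)C)C(C)C
F4 | step 4 | 4-[4-(benzyloxy)benzyloxy]-2,6-dihydroxybenzaldehyde | O=Cc1c(O)cc(OCc2ccc(OCc3ccccc3)cc2)cc1O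
F5 | step 4 | 4-[4-(benzyloxy)benzyloxy]-2,6-bis(triisopropylsilyloxy)benzaldehyde | O=Cc1c(O[Si](C(C)C)(C(C)C)C(C)C)cc(OCc2ccc(OCc3ccccc3)cc2)cc1O[Si](C(C)C)(C(C)C)C(C)C
F6 | step 4 | (R)-N-{(E)-[4-[4-(benzyloxy)benzyloxy]-2,6-bis(triisopropylsilyloxy)phenyl]methylidene}-2-methylpropane-2-sulfinamide | CC(C)(C)[S@@](=O)/N=C/c1c(O[Si](C(C)C)(C(C)C)C(C)C)cc(OCc2ccc(OCc3ccccc3)cc2)cc1O[Si](C(C)C)(C(C)C)C(C)C
F7 | step 4 | (R)-N-{(1S)-1-[4-[4-(benzyloxy)benzyloxy]-2,6-bis(triisopropylsilyloxy)phenyl]-5-chloropentyl}-2-methylpropane-2-sulfinamide | CC(C)(C)[S@@](=O)N[C@@H](CCCCCl)c1c(O[Si](C(C)C)(C(C)C)C(C)C)cc(OCc2ccc(OCc3ccccc3)cc2)cc1O[Si](C(C)C)(C(C)C)C(C)C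
F8 | step 4 | (2S)-2-{4-[4-(benzyloxy)benzyloxy]-2,6-bis(triisopropylsilyloxy)phenyl}-1-[(R)-tert-butylsulfinyl]piperidine | CC(C)(C)[S@@](=O)N1CCCC[C@H]1c1c(O[Si](C(C)C)(C(C)C)C(C)C)cc(OCc2ccc(OCc3ccccc3)cc2)cc1O[Si](C(C)C)(C(C)C)C(C)C
F9 | step 4 | (2S)-2-{4-[4-(benzyloxy)benzyloxy]-2,6-bis(triisopropylsilyloxy)phenyl}piperidine | N1CCCC[C@H]1c1c(O[Si](C(C)C)(C(C)C)C(C)C)cc(OCc2ccc(OCc3ccccc3)cc2)cc1O[Si](C(C)C)(C(C)C)C(C)C
F10 | step 2 | tert-butyl (2S)-2-formylpiperidine-1-carboxylate | CC(C)(C)OC(=O)N1CCCC[C@H]1C=O
F11 | step 2 | tert-butyl (2S)-2-ethynylpiperidine-1-carboxylate | CC(C)(C)OC(=O)N1CCCC[C@H]1C#C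
F12 | step 3 | cyclobutane-1,3-dione | O=C1CC(=O)C1
F13 | step 7 | 6-[4-(benzyloxy)benzyloxy]-3-[(2S)-1-(tert-butoxycarbonyl)piperidin-2-yl]-2,4-bis(triisopropylsilyloxy)benzoic acid | CC(C)(C)OC(=O)N1CCCC[C@H]1c1c(O[Si](C(C)C)(C(C)C)C(C)C)cc(OCc2ccc(OCc3ccccc3)cc2)c(C(=O)O)c1O[Si](C(C)C)(C(C)C)C(C)C
F14 | step 7 | 6-[4-(benzyloxy)benzyloxy]-3-[(2S)-1-(tert-butoxycarbonyl)piperidin-2-yl]-2,4-bis(triisopropylsilyloxy)benzoyl chloride | CC(C)(C)OC(=O)N1CCCC[C@H]1c1c(O[Si](C(C)C)(C(C)C)C(C)C)cc(OCc2ccc(OCc3ccccc3)cc2)c(C(=O)Cl)c1O[Si](C(C)C)(C(C)C)C(C)C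
A1 | alternative 1 | (R)-N-{(E)-[2,6-bis(benzyloxy)-4-(methoxymethoxy)phenyl]methylidene}-2-methylpropane-2-sulfinamide | CC(C)(C)[S@@](=O)/N=C/c1c(OCc2ccccc2)cc(OCOC)cc1OCc1ccccc1
A2 | alternative 1 | 4-chlorobutylmagnesium bromide | ClCCCC[Mg]Br
A3 | alternative 1 | (2S)-2-[2,6-bis(benzyloxy)-4-(methoxymethoxy)phenyl]-1-[(R)-tert-butylsulfinyl]piperidine | CC(C)(C)[S@@](=O)N1CCCC[C@H]1c1c(OCc2ccccc2)cc(OCOC)cc1OCc1ccccc1
A4 | alternative 2 | (3S)-3-{3,5-bis(benzyloxy)-4-[(2S)-1-methylpiperidin-2-yl]phenoxy}-3-{4-[(benzyloxycarbonyl)oxy]phenyl}propanoic acid | CN1CCCC[C@H]1c1c(OCc2ccccc2)cc(O[C@@H](CC(=O)O)c2ccc(OC(=O)OCc3ccccc3)cc2)cc1OCc1ccccc1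
A5 | alternative 2 | benzyl 4-{(2S)-5,7-bis(benzyloxy)-6-[(2S)-1-methylpiperidin-2-yl]-4-oxo-3,4-dihydro-2H-chromen-2-yl}phenyl carbonate | CN1CCCC[C@H]1c1c(OCc2ccccc2)cc2c(c1OCc1ccccc1)C(=O)C[C@@H](c1ccc(OC(=O)OCc3ccccc3)cc1)O2
A6 | alternative 3 | 3-[(4-methoxybenzyl)oxy]cyclobut-2-en-1-one | COc1ccc(COC2=CC(=O)C2)cc1
A7 | alternative 3 | tert-butyl (2S)-2-{2-hydroxy-4-[(4-methoxybenzyl)oxy]-6-(triisopropylsilyloxy)phenyl}piperidine-1-carboxylate | CC(C)(C)OC(=O)N1CCCC[C@H]1c1c(O)cc(OCc2ccc(OC)cc2)cc1O[Si](C(C)C)(C(C)C)C(C)C
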